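The carbocyclic ring of the tetrahydroquinoline (C4a, C5, C6, C7, C8, C8a) is treated as a masked 4,4-disubstituted cyclohex-2-enone: C8a is the former carbonyl carbon, C4a its α′-carbon and the quaternary C6 the γ-carbon. A catalytic asymmetric Robinson annulation of a racemic acyclic α-aryl aldehyde with methyl vinyl ketone forms C5–C6 (Michael addition, setting the C6 stereocentre) and C7–C8 (aldol condensation) in one operation; the precursor contains neither ring. Since C6 is quaternary, the enone can enolise only towards C4a, so propargylamine annulation fuses the pyridine there; hydrogenation of C7=C8 and Boc-to-formyl exchange finish the route.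

Key step: step 3

Remark: atom numbers C4a to C8a are the quinoline numbers of the target, whose stereocentre C6 is (S).

Assumption: the hydrogen-bond-directed enamine model (E-enamine with the aryl group anti to nitrogen, enone delivered to the face syn to the sulfonamide) is taken to hold for aldehyde 4; it predicts that the (R)-configured catalyst gives the (S)-enone 7. Should the sense prove opposite, the (S)-catalyst would be used with no other change.

Step 1
Reactants: 1 3,4-dimethoxyphenylacetonitrile; 2 tert-butyl N-(2-bromoethyl)-N-methylcarbamate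
Product: 3 tert-butyl N-[3-cyano-3-(3,4-dimethoxyphenyl)propyl]-N-methylcarbamate (racemic)
Conditions: LiN(SiMe3)2, THF, −78 °C; then 2, −78 °C to 23 °C
Reagents that add atoms: none
Why: SN2 alkylation of the lithiated benzylic nitrile with the primary bromide should proceed cleanly at low temperature because the carbamate has no N–H; the new stereocentre is racemic, which is harmless since it becomes planar in step 3.

Step 2
Reactants: 3 tert-butyl N-[3-cyano-3-(3,4-dimethoxyphenyl)propyl]-N-methylcarbamate
Product: 4 tert-butyl N-[3-(3,4-dimethoxyphenyl)-4-oxobutyl]-N-methylcarbamate (racemic)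
Conditions: i-Bu2AlH, toluene/CH2Cl2, −78 °C; then aqueous citric acid, 0 °C
Reagents that add atoms: water, O
Why: Partial reduction of a nitrile with i-Bu2AlH should stop at the N-aluminated aldimine at −78 °C, which hydrolyses to the aldehyde on mildly acidic work-up, while the tert-butyl carbamate is not reduced at this temperature.

Step 3
Reactants: 4 tert-butyl N-[3-(3,4-dimethoxyphenyl)-4-oxobutyl]-N-methylcarbamate; 5 methyl vinyl ketone
Product: 7 tert-butyl N-{2-[(1S)-1-(3,4-dimethoxyphenyl)-4-oxocyclohex-2-en-1-yl]ethyl}-N-methylcarbamate, via keto aldehyde 6 (not isolated)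
Conditions: (R)-N-(4-dodecylphenylsulfonyl)pyrrolidine-2-carboxamide (20 mol %), 4 Å molecular sieves, ClCH2CH2Cl, 23 °C; then pyrrolidine/AcOH (cat.), 40 °C, same flask
Reagents that add atoms: none
Why: The racemic aldehyde condenses with the catalyst to one (E)-enamine in which the future C6 is planar, so both enantiomers of 4 converge; the sulfonamide N–H hydrogen-bonds the carbonyl of 5 and delivers its CH2 terminus to one enamine face, forming C5–C6 and the quaternary stereocentre, and hydrolysis releases keto aldehyde 6. Pyrrolidinium acetate then turns the methyl ketone into its enamine, which adds to the neighbouring aldehyde and loses water to form C7=C8. The closest known reaction type is the amine-catalysed asymmetric Robinson annulation of α,α-disubstituted aldehydes with vinyl ketones (Yamada–Otani condensation). The ring closes by a 6-(enolendo)-exo-trig aldol addition followed by E1cB dehydration. The stereocentre is under catalyst control (enantioface selection in the Michael addition) and cannot epimerise afterwards because it carries no hydrogen. The step needs a clean crossed reaction, which is secured because the aldehyde in 6 is non-enolisable and only the methyl group of the ketone can reach it through a six-membered transition state.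

Step 4
Reactants: 7 tert-butyl N-{2-[(1S)-1-(3,4-dimethoxyphenyl)-4-oxocyclohex-2-en-1-yl]ethyl}-N-methylcarbamate; 8 propargylamine
Product: 11 tert-butyl N-{2-[(6S)-6-(3,4-dimethoxyphenyl)-5,6-dihydroquinolin-6-yl]ethyl}-N-methylcarbamate, via N-propargyl dienamine 9 (not isolated), via dihydropyridine 10 (not isolated)
Conditions: NaAuCl4·2H2O (5 mol %), EtOH, 80 °C, air
Reagents that add atoms: none
Why: In this gold-catalysed amination/annulation/aromatisation of a ketone with propargylamine, the N-propargyl imine can tautomerise only to the enamine towards the α′-carbon (the γ-carbon is quaternary), whose 6-endo-dig attack on the gold-activated alkyne and air oxidation of the resulting dihydropyridine should fuse the pyridine at C4a/C8a without touching the stereocentre.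

Step 5
Reactants: 11 tert-butyl N-{2-[(6S)-6-(3,4-dimethoxyphenyl)-5,6-dihydroquinolin-6-yl]ethyl}-N-methylcarbamate
Product: 12 tert-butyl N-{2-[(6S)-6-(3,4-dimethoxyphenyl)-5,6,7,8-tetrahydroquinolin-6-yl]ethyl}-N-methylcarbamate
Conditions: H2 (1 atm), 10% Pd/C, EtOAc, 23 °C
Reagents that add atoms: none
Why: Heterogeneous hydrogenation of the C7=C8 bond, a 2-alkenylpyridine-type alkene, should be far faster than reduction of the pyridine or the arene at atmospheric pressure; no new stereocentre forms and the quaternary one is untouched.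

Step 6
Reactants: 12 tert-butyl N-{2-[(6S)-6-(3,4-dimethoxyphenyl)-5,6,7,8-tetrahydroquinolin-6-yl]ethyl}-N-methylcarbamate
Product: 14 N-{2-[(6S)-6-(3,4-dimethoxyphenyl)-5,6,7,8-tetrahydroquinolin-6-yl]ethyl}-N-methylformamide, via tortuosamine 13 (not isolated)
Conditions: HCO2H (neat), 40 °C; then Ac2O, 0 °C to 23 °C; aqueous NaHCO3 work-up
Reagents that add atoms: formic acid, O=CO
Why: Acidolysis of the tert-butyl carbamate in formic acid should release the secondary amine, which is N-formylated by acetic formic anhydride generated in the same flask; the pyridine and the aryl ethers are inert.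

Compound list
1 | 3,4-dimethoxyphenylacetonitrile | COc1ccc(CC#N)cc1OC | starting material
2 | tert-butyl N-(2-bromoethyl)-N-methylcarbamate | CN(CCBr)C(=O)OC(C)(C)C | starting material
3 | tert-butyl N-[3-cyano-3-(3,4-dimethoxyphenyl)propyl]-N-methylcarbamate (racemic) | COc1ccc(C(C#N)CCN(C)C(=O)OC(C)(C)C)cc1OC | intermediate
4 | tert-butyl N-[3-(3,4-dimethoxyphenyl)-4-oxobutyl]-N-methylcarbamate (racemic) | COc1ccc(C(C=O)CCN(C)C(=O)OC(C)(C)C)cc1OC | intermediate
5 | methyl vinyl ketone (but-3-en-2-one) | CC(=O)C=C | starting material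
6 | tert-butyl N-[(3R)-3-(3,4-dimethoxyphenyl)-3-formyl-6-oxoheptyl]-N-methylcarbamate (keto aldehyde, not isolated) | COc1ccc([C@@](CCC(C)=O)(CCN(C)C(=O)OC(C)(C)C)C=O)cc1OC | intermediate
7 | tert-butyl N-{2-[(1S)-1-(3,4-dimethoxyphenyl)-4-oxocyclohex-2-en-1-yl]ethyl}-N-methylcarbamate | COc1ccc([C@@]2(CCN(C)C(=O)OC(C)(C)C)C=CC(=O)CC2)cc1OC | intermediate
8 | propargylamine (prop-2-yn-1-amine) | NCC#C | starting material
9 | tert-butyl N-{2-[(1S)-1-(3,4-dimethoxyphenyl)-4-(prop-2-yn-1-ylamino)cyclohexa-2,4-dien-1-yl]ethyl}-N-methylcarbamate (N-propargyl dienamine, not isolated) | COc1ccc([C@@]2(CCN(C)C(=O)OC(C)(C)C)C=CC(NCC#C)=CC2)cc1OC | intermediate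
10 | tert-butyl N-{2-[(6S)-6-(3,4-dimethoxyphenyl)-2,4a,5,6-tetrahydroquinolin-6-yl]ethyl}-N-methylcarbamate (dihydropyridine, C4a epimers, not isolated) | COc1ccc([C@@]2(CCN(C)C(=O)OC(C)(C)C)C=CC3=NCC=CC3C2)cc1OC | intermediate
11 | tert-butyl N-{2-[(6S)-6-(3,4-dimethoxyphenyl)-5,6-dihydroquinolin-6-yl]ethyl}-N-methylcarbamate | COc1ccc([C@@]2(CCN(C)C(=O)OC(C)(C)C)C=Cc3ncccc3C2)cc1OC | intermediate
12 | tert-butyl N-{2-[(6S)-6-(3,4-dimethoxyphenyl)-5,6,7,8-tetrahydroquinolin-6-yl]ethyl}-N-methylcarbamate | COc1ccc([C@@]2(CCN(C)C(=O)OC(C)(C)C)CCc3ncccc3C2)cc1OC | intermediate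
13 | 2-[(6S)-6-(3,4-dimethoxyphenyl)-5,6,7,8-tetrahydroquinolin-6-yl]-N-methylethan-1-amine (tortuosamine, not isolated) | COc1ccc([C@@]2(CCNC)CCc3ncccc3C2)cc1OC | intermediate
14 | N-{2-[(6S)-6-(3,4-dimethoxyphenyl)-5,6,7,8-tetrahydroquinolin-6-yl]ethyl}-N-methylformamide (N-formyltortuosamine) | COc1ccc([C@@]2(CCN(C)C=O)CCc3ncccc3C2)cc1OC | target

Total step count: 6. Longest linear sequence: 6 steps (1 → 3 → 4 → 7 → 11 → 12 → 14).

Steps most likely to fail

Step 3. Enamine formation from the hindered α-branched aldehyde may be slow, and facial selectivity in the Michael addition may be poor. The fallback sets out from 4 and 5 and returns at 7. The annulation would be run without chiral information (KOH, MeOH, 0 °C to 23 °C) to give racemic tert-butyl N-{2-[1-(3,4-dimethoxyphenyl)-4-oxocyclohex-2-en-1-yl]ethyl}-N-methylcarbamate F1. Dehydrogenation with 2-iodoxybenzoic acid (DMSO, 70 °C) would give the achiral tert-butyl N-{2-[1-(3,4-dimethoxyphenyl)-4-oxocyclohexa-2,5-dien-1-yl]ethyl}-N-methylcarbamate F2. A desymmetrising enantioselective conjugate reduction of one of its two enantiotopic C=C bonds (Cu(OAc)2·H2O, the DTBM-SEGPHOS enantiomer that gives the (S)-product, (EtO)2MeSiH, t-BuOH, toluene, 0 °C, one equivalent of silane) would then deliver 7. The stereocentre is thus set by differentiation of two alkenes and not by C–C bond formation.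

Step 4. The primary amine may add in conjugate fashion to the enone, condensation at the hindered carbonyl may be slow, and aromatisation may stall. The fallback sets out from 7 and returns at 11. The kinetic α′-enolate of 7 (LiN(i-Pr)2, THF, −78 °C), which can form only towards the future C4a, would be alkylated with 2-(2-iodoethyl)-1,3-dioxolane (DMPU, −78 °C to 0 °C) to give tert-butyl N-{2-[(1S)-5-[2-(1,3-dioxolan-2-yl)ethyl]-1-(3,4-dimethoxyphenyl)-4-oxocyclohex-2-en-1-yl]ethyl}-N-methylcarbamate F3. Heating with NH2OH·HCl in aqueous EtOH/AcOH would unmask tert-butyl N-{2-[(1S)-1-(3,4-dimethoxyphenyl)-4-oxo-5-(3-oxopropyl)cyclohex-2-en-1-yl]ethyl}-N-methylcarbamate F4. Its oxime should cyclise and dehydrate to the pyridine 11 (1,5-dicarbonyl/hydroxylamine pyridine synthesis, no oxidant needed).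

Step 1. The benzylic nitrile may be alkylated twice, and the strong base may cause elimination or cyclisation of the bromoethyl carbamate. The fallback sets out from 1 and returns at 3. Compound 1 would first be C-acylated with dimethyl carbonate (NaH, THF, 60 °C) to methyl 2-cyano-2-(3,4-dimethoxyphenyl)acetate F5. Its single acidic hydrogen allows alkylation with 2 under mild base (Cs2CO3, DMF, 40 °C) to give methyl 4-[(tert-butoxycarbonyl)(methyl)amino]-2-cyano-2-(3,4-dimethoxyphenyl)butanoate F6. Saponification (LiOH, THF/H2O, 23 °C) would give 4-[(tert-butoxycarbonyl)(methyl)amino]-2-cyano-2-(3,4-dimethoxyphenyl)butanoic acid F7, which should decarboxylate on gentle warming with AcOH to 3.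

Further compounds
F1 | step 3 | tert-butyl N-{2-[1-(3,4-dimethoxyphenyl)-4-oxocyclohex-2-en-1-yl]ethyl}-N-methylcarbamate (racemic) | COc1ccc(C2(CCN(C)C(=O)OC(C)(C)C)C=CC(=O)CC2)cc1OC
F2 | step 3 | tert-butyl N-{2-[1-(3,4-dimethoxyphenyl)-4-oxocyclohexa-2,5-dien-1-yl]ethyl}-N-methylcarbamate | COc1ccc(C2(CCN(C)C(=O)OC(C)(C)C)C=CC(=O)C=C2)cc1OC
F3 | step 4 | tert-butyl N-{2-[(1S)-5-[2-(1,3-dioxolan-2-yl)ethyl]-1-(3,4-dimethoxyphenyl)-4-oxocyclohex-2-en-1-yl]ethyl}-N-methylcarbamate | COc1ccc([C@@]2(CCN(C)C(=O)OC(C)(C)C)C=CC(=O)C(CCC3OCCO3)C2)cc1OC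
F4 | step 4 | tert-butyl N-{2-[(1S)-1-(3,4-dimethoxyphenyl)-4-oxo-5-(3-oxopropyl)cyclohex-2-en-1-yl]ethyl}-N-methylcarbamate | COc1ccc([C@@]2(CCN(C)C(=O)OC(C)(C)C)C=CC(=O)C(CCC=O)C2)cc1OC
F5 | step 1 | methyl 2-cyano-2-(3,4-dimethoxyphenyl)acetate | COc1ccc(C(C#N)C(=O)OC)cc1OC
F6 | step 1 | methyl 4-[(tert-butoxycarbonyl)(methyl)amino]-2-cyano-2-(3,4-dimethoxyphenyl)butanoate | COc1ccc(C(C#N)(CCN(C)C(=O)OC(C)(C)C)C(=O)OC)cc1OC
F7 | step 1 | 4-[(tert-butoxycarbonyl)(methyl)amino]-2-cyano-2-(3,4-dimethoxyphenyl)butanoic acid | COc1ccc(C(C#N)(CCN(C)C(=O)OC(C)(C)C)C(=O)O)cc1OC
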